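In a closed, stirred vessel the substrate can turn to target only with gas that has crossed into solution, and we want to know what the new flask holds at 8.0 h.

| setting | Thursday's | Monday's | flask |
|---|---|---|---|
| substrate | 28 mM | 44 mM | 20 mM |
| gas phase | 2.6 mM (held) | 2.6 mM (held) | 2.6 mM (held) |
| remark | run made earlier | run made earlier |  |
| time |  |  | 8.0 h |

| run | time / h | target / % |
|---|---|---|
| Thursday's | 0.500 | 2 |
| Thursday's | 1.33 | 7 |
| Thursday's | 2.50 | 4 |
| Thursday's | 4.00 | 11 |
| Thursday's | 6.00 | 14 |
| Thursday's | 8.00 | 14 |
| Thursday's | 10.0 | 20 |
| Monday's | 0.500 | 2 |
| Monday's | 1.33 | 1 |
| Monday's | 2.50 | 8 |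
| Monday's | 4.00 | 11 |
| Monday's | 6.00 | 14 |
| Monday's | 8.00 | 13 |
| Monday's | 10.0 | 16 |

(scatter of a reading: 2 percentage points)

- at the start none of the gas is dissolved
- reactions considered so far: gas phase <-> dissolved gas; substrate -> side product; substrate + dissolved gas -> target; target <-> isomer of the product

- ochre: doubling the saturation concentration of gas phase, all else as stated
- blue: doubling the transfer coefficient of the gas phase, all else as stated

* how much target there is at 8.0 h, in percent of the substrate charged
* the change that raises the amount of target at 8.0 h, in percent of the substrate charged most ("none" if none brings more than 2 percentage points) (ochre / blue / none)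
* amount of target at 8.0 h, in percent of the substrate charged, after ochre

Going from Thursday's 28 mM to Monday's 44 mM, a factor of 1.57, the percent of target at 8.00 h reads 14 % and 13 %, with a scatter of 2 percentage points. We therefore read target formation as pseudo-first-order in substrate, with c(dissolved gas) folded into the constant, and expect the new flask to follow the same percent curve. The first way to its number is simply the mean of those two readings, 13.5 %. The second uses other readings: integrating the rate, the part of the charge that is not target decays as exp(−κt), and the mean of the readings at 10.0 h gives 0.0198 h⁻¹ for κ, the yield constant, hence 14.7 % at 8.0 h. The two ways agree within the scatter, so we commit to the second. If κ follows c(dissolved gas), ochre doubles it and gives 27.2 %, while blue reaches the same saturation sooner, and we expect little from that.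

The forecast gives 15 % (range 13 % to 18 %), chooses ochre, and puts that change at 27 % (21 % to 32 %), holding that “dissolved gas sits near saturation”.

The new flask gives 16.4 %; ochre is best, gaining 11 points against 2.1 points for blue, and it reaches 27.4 %.

    gas phase ⇌ dissolved gas, rate k1*(csat - [dissolved gas]) (kL = 1.32 h⁻¹)
    substrate → side product (k = 0.00290 h⁻¹)
    substrate + dissolved gas → target (k = 26.6 M⁻¹ h⁻¹)
    target ⇌ isomer of the product (K = 2.10, k = 0.279 h⁻¹)

Back on the new flask, κ gives 14.7 % against 16.4 %, but it is a net constant: target stands at 16.4 % rather than 31.6 % without the step to the isomer of the product, and rather than 30.6 % at ten times the hour, the two acting together. Read at 4.35 h or at 14.2 h instead, this flask stands 5 points from 16.4 %, outside the forecast's range of 13 % to 18 %. On the neighbouring flask read at 15 h, κ gives 25.7 %, and that flask holds 21.9 %.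

(Readings and results are calculated on assumed constants, noise included.)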